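The one ring is built by inserting ethylene into a cyclobutenone; the quaternary carbon, the hydroxypropyl arm and the enal are added afterwards.

Target (one ring, three contiguous stereocenters, Z enal) ⇐ silyl-protected hydroxypropyl ketone: the formyl-ethylidene unit and the free alcohol are unveiled together in the last step.
Ketone ⇐ (4R)-3-homofarnesyl-4-methylcyclohex-2-enone: methyl cuprate adds anti to the C4 methyl (quaternary carbon), the enolate is allylated anti to the side chain, and allyl becomes the hydroxypropyl arm.
Enone ⇐ racemic 3-homofarnesyl-4-methylcyclobut-2-enone + ethylene: a rhodium-catalysed, enantioconvergent [4+2] forms the CH2–C(=O) and CH2–CHMe ring bonds and closes the only ring.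
Enabling feature: the cyclohexane has one unsubstituted CH2–CH2 edge between the sp2 ring carbon (later the alkylidene carbon) and the CHMe carbon; the other four ring atoms (alkylidene C, CH bearing the arm, quaternary C, CHMe) are contiguous and map onto a cyclobutenone (a masked vinylketene), the CH2–CH2 edge onto ethylene.
Cyclobutenone ⇐ ketene/ynol ether [2+2], then homofarnesyllithium addition with carbonyl transposition; the side chain comes from (3E,7E)-homofarnesol.

Key step: step 4

Remark: "homofarnesyl" means (3E,7E)-4,8,12-trimethyltrideca-3,7,11-trien-1-yl; (3E,7E)-homofarnesol is assumed to be a commercial fragrance intermediate.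
Remark: the sense of induction of the bisphosphine in step 4 cannot be predicted from precedent; the ligand enantiomer that leads to the (4R)-enone is assigned by a test reaction.

Step 1
Reactants: 1 (3E,7E)-homofarnesol
Product: 2 (3E,7E)-homofarnesyl iodide
Conditions: PPh3, I2, imidazole, CH2Cl2, 0 °C to rt
Reagents that add atoms: iodine (II)
Why: Appel-type iodination of the primary homoallylic alcohol under neutral conditions should leave the three trisubstituted alkenes and their E geometry untouched; no stereocenter is formed.

Step 2
Reactants: 3 ethoxyethyne; 4 propanoyl chloride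
Product: 6 rac-3-ethoxy-4-methylcyclobut-2-en-1-one, via methylketene 5 (not isolated)
Conditions: Et3N, Et2O, rt, slow addition of 4 to excess 3
Reagents that add atoms: none
Why: Thermal ketene–ynol ether [2+2] cycloaddition, in which the ketene carbonyl carbon bonds to the nucleophilic unsubstituted alkyne carbon to give the 3-ethoxy regioisomer; the CHMe stereocenter is racemic, which does not matter because step 4 is enantioconvergent.

Step 3
Reactants: 2 (3E,7E)-homofarnesyl iodide; 6 rac-3-ethoxy-4-methylcyclobut-2-en-1-one
Product: 9 rac-3-homofarnesyl-4-methylcyclobut-2-en-1-one, via homofarnesyllithium 7 (not isolated), via lithium cyclobutenolate adduct 8 (not isolated)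
Conditions: 2, t-BuLi (2 equiv), Et2O/pentane, −78 °C; then 6, THF, −78 °C; then 1 M aq. HCl, 0 °C
Reagents that add atoms: water (O)
Why: Iodine–lithium exchange, 1,2-addition to the vinylogous ester and acid hydrolysis with allylic transposition (the four-membered-ring version of the Stork–Danheiser sequence) should place the chain on the β-carbon of a new cyclobutenone; the CHMe center stays racemic.

Step 4
Reactants: 9 rac-3-homofarnesyl-4-methylcyclobut-2-en-1-one; 10 ethylene
Product: 12 (4R)-3-homofarnesyl-4-methylcyclohex-2-en-1-one, via rhodacyclopentenone 11 (not isolated)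
Conditions: [RhCl(C2H4)2]2 (2.5 mol %), DTBM-SEGPHOS (6 mol %, enantiomer as required for 12), ethylene (10 bar), toluene, 70 °C
Reagents that add atoms: none
Why: Proposed new method: monovalent rhodium should insert into the strained acyl–C(sp3) bond of 9 (C1–C4, the only σ bond that is both next to the carbonyl group and attached to sp3 carbon) to give rhodacyclopentenone 11, which equilibrates with an η4-vinylketene complex in which the methyl-bearing carbon is planar, so that both enantiomers of 9 feed one manifold; ethylene then inserts into the Rh–CHMe bond (new CH2–CHMe bond) and acyl–alkyl reductive elimination from the seven-membered rhodacycle forms the CH2–C(=O) bond. The closest known reaction types are the rhodium-catalysed ring-opening coupling of cyclobutenones with alkenes to cyclohexenones, the nickel-catalysed [4+2] of cyclobutenones with alkynes and the enantioselective rhodium/DTBM-SEGPHOS "cut-and-sew" insertion of alkenes into cyclobutanones; new here are ethylene as the partner and the enantioconvergent setting of a stereocenter at the migrating carbon. The six-membered ring is closed by a formal intermolecular [4+2] annulation, a two-carbon ring expansion of the four-membered ring driven by strain release. The only new stereocenter (C4 of 12, R) should be set in the ethylene insertion under control of the chiral bisphosphine. The step needs site selectivity in the C–C cleavage, which the substrate secures because the other acyl bond goes to sp2 carbon, and chemoselectivity for ethylene over the three trisubstituted side-chain alkenes, which are too hindered to insert and are outcompeted under ethylene pressure; the moderate temperature should limit thermal electrocyclic opening to the free vinylketene and decarbonylation.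

Step 5
Reactants: 12 (4R)-3-homofarnesyl-4-methylcyclohex-2-en-1-one
Product: 14 (2S,3R,4R)-2-allyl-3-homofarnesyl-3,4-dimethylcyclohexan-1-one, via lithium enolate 13 (not isolated)
Conditions: Me2CuLi (from CuI and MeLi), Et2O, −20 to 0 °C; then allyl iodide, DMPU, THF, 0 °C to rt
Reagents that add atoms: lithium dimethylcuprate ([Li+].C[Cu-]C); allyl iodide (C=CCI)
Why: Gilman conjugate addition should create the quaternary carbon with the new methyl anti to the C4 methyl (C3 R), and the regiospecific enolate 13 should then be C-allylated anti to the pseudoaxial homofarnesyl chain on the neighbouring quaternary carbon (C2 S) in a conjugate addition–enolate trapping sequence.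

Step 6
Reactants: 14 (2S,3R,4R)-2-allyl-3-homofarnesyl-3,4-dimethylcyclohexan-1-one
Product: 16 (2S,3R,4R)-3-homofarnesyl-2-(3-hydroxypropyl)-3,4-dimethylcyclohexan-1-one, via B-alkyl-9-BBN adduct 15 (not isolated)
Conditions: 9-BBN, THF, 0 °C to rt; then 30% H2O2, 3 M aq. NaOH, 0 °C
Reagents that add atoms: hydrogen peroxide (OO)
Why: Anti-Markovnikov hydroboration–oxidation, in which bulky 9-BBN should react with the monosubstituted alkene much faster than with the trisubstituted alkenes or the hindered ketone, while the cold, brief oxidative work-up avoids epimerisation next to the ketone; no new stereocenter.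

Step 7
Reactants: 16 (2S,3R,4R)-3-homofarnesyl-2-(3-hydroxypropyl)-3,4-dimethylcyclohexan-1-one
Product: 17 (2S,3R,4R)-2-[3-(tert-butyldimethylsilyloxy)propyl]-3-homofarnesyl-3,4-dimethylcyclohexan-1-one
Conditions: TBSCl, imidazole, DMF, rt
Reagents that add atoms: tert-butyldimethylsilyl chloride (CC(C)(C)[Si](C)(C)Cl)
Why: Standard silylation of the primary alcohol, needed so that the hydroxyl group cannot capture the tertiary allylic cation formed in step 9.

Step 8
Reactants: 18 1-ethoxyprop-1-ene (E/Z mixture)
Product: 20 (Z)-2-bromo-1-ethoxyprop-1-ene, via 1,2-dibromo-1-ethoxypropane 19 (not isolated)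
Conditions: Br2, pentane, −40 °C; then PhNEt2, 90 °C, distillation
Reagents that add atoms: bromine (BrBr)
Why: Bromine addition to the enol ether and dehydrobromination of the α-bromo ether (loss of the activated bromide at the oxygen-bearing carbon) should give the 2-bromovinyl ether, as in the known preparation of 2-bromovinyl ethyl ether; the Z isomer is the productive one, and any E isomer only fragments to propyne after lithiation.

Step 9
Reactants: 17 (2S,3R,4R)-2-[3-(tert-butyldimethylsilyloxy)propyl]-3-homofarnesyl-3,4-dimethylcyclohexan-1-one; 20 (Z)-2-bromo-1-ethoxyprop-1-ene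
Product: 24 (2Z)-2-[(2S,3R,4R)-3-homofarnesyl-2-(3-hydroxypropyl)-3,4-dimethylcyclohexylidene]propanal (target), via 2-ethoxyvinyllithium reagent 21 (not isolated), via lithium alkoxide adduct 22 (not isolated), via silyl ether of the enal 23 (not isolated)
Conditions: 20 (3 equiv), t-BuLi (6 equiv), THF, −78 °C; then 17, −78 to −40 °C; then 1 M aq. HCl, THF, 0 °C to rt
Reagents that add atoms: water (O)
Why: Bromine–lithium exchange gives a 2-ethoxyvinyllithium (a masked α-formyl vinyl anion) that adds 1,2 to the ketone, and aqueous acid should then ionise the tertiary allylic alcohol, hydrolyse the enol ether to the conjugated enal (formyl olefination) and finally cleave the silyl ether; the carbinol center is destroyed and the tetrasubstituted alkene is expected to settle as the Z isomer, which puts the slim formyl group rather than the methyl next to the substituted ring carbon.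

Compound list
1 | (3E,7E)-homofarnesol, (3E,7E)-4,8,12-trimethyltrideca-3,7,11-trien-1-ol | OCC/C=C(\C)CC/C=C(\C)CCC=C(C)C | starting material
2 | (3E,7E)-homofarnesyl iodide | ICC/C=C(\C)CC/C=C(\C)CCC=C(C)C | intermediate
3 | ethoxyethyne | CCOC#C | starting material
4 | propanoyl chloride | CCC(Cl)=O | starting material
5 | methylketene | CC=C=O | intermediate
6 | rac-3-ethoxy-4-methylcyclobut-2-en-1-one | CCOC1=CC(=O)C1C | intermediate
7 | homofarnesyllithium | [Li]CC/C=C(\C)CC/C=C(\C)CCC=C(C)C | intermediate
8 | lithium 3-ethoxy-1-homofarnesyl-4-methylcyclobut-2-en-1-olate | CCOC1=CC(O[Li])(CC/C=C(\C)CC/C=C(\C)CCC=C(C)C)C1C | intermediate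
9 | rac-3-homofarnesyl-4-methylcyclobut-2-en-1-one | CC1C(=O)C=C1CC/C=C(\C)CC/C=C(\C)CCC=C(C)C | intermediate
10 | ethylene | C=C | starting material
11 | 4-homofarnesyl-5-methyl-1-rhodacyclopent-3-en-2-one (ligands omitted) | CC1[Rh]C(=O)C=C1CC/C=C(\C)CC/C=C(\C)CCC=C(C)C | intermediate
12 | (4R)-3-homofarnesyl-4-methylcyclohex-2-en-1-one | O=C1CC[C@@H](C)C(CC/C=C(\C)CC/C=C(\C)CCC=C(C)C)=C1 | intermediate
13 | lithium (3R,4R)-3-homofarnesyl-3,4-dimethylcyclohex-1-en-1-olate | CC(C)=CCC/C(C)=C/CC/C(C)=C/CC[C@]1(C)[C@H](C)CCC(O[Li])=C1 | intermediate
14 | (2S,3R,4R)-2-allyl-3-homofarnesyl-3,4-dimethylcyclohexan-1-one | CC(C)=CCC/C(C)=C/CC/C(C)=C/CC[C@]1(C)[C@H](C)CCC(=O)[C@H]1CC=C | intermediate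
15 | 9-{3-[(1S,2R,3R)-2-homofarnesyl-2,3-dimethyl-6-oxocyclohexyl]propyl}-9-borabicyclo[3.3.1]nonane | CC(C)=CCC/C(C)=C/CC/C(C)=C/CC[C@]1(C)[C@H](C)CCC(=O)[C@H]1CCCB1C2CCCC1CCC2 | intermediate
16 | (2S,3R,4R)-3-homofarnesyl-2-(3-hydroxypropyl)-3,4-dimethylcyclohexan-1-one | CC(C)=CCC/C(C)=C/CC/C(C)=C/CC[C@]1(C)[C@H](C)CCC(=O)[C@H]1CCCO | intermediate
17 | (2S,3R,4R)-2-[3-(tert-butyldimethylsilyloxy)propyl]-3-homofarnesyl-3,4-dimethylcyclohexan-1-one | CC(C)=CCC/C(C)=C/CC/C(C)=C/CC[C@]1(C)[C@H](C)CCC(=O)[C@H]1CCCO[Si](C)(C)C(C)(C)C | intermediate
18 | 1-ethoxyprop-1-ene (E/Z mixture) | CCOC=CC | starting material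
19 | 1,2-dibromo-1-ethoxypropane | CCOC(Br)C(C)Br | intermediate
20 | (Z)-2-bromo-1-ethoxyprop-1-ene | CCO/C=C(\Br)C | intermediate
21 | (1-ethoxyprop-1-en-2-yl)lithium, Li cis to OEt | CCO/C=C(\[Li])C | intermediate
22 | lithium (2S,3R,4R)-2-[3-(tert-butyldimethylsilyloxy)propyl]-1-[(Z)-1-ethoxyprop-1-en-2-yl]-3-homofarnesyl-3,4-dimethylcyclohexan-1-olate (configuration at C1 not assigned; both epimers converge) | CC(C)=CCC/C(C)=C/CC/C(C)=C/CC[C@]1(C)[C@H](C)CCC(O[Li])(/C(C)=C\OCC)[C@H]1CCCO[Si](C)(C)C(C)(C)C | intermediate
23 | (2Z)-2-[(2S,3R,4R)-2-[3-(tert-butyldimethylsilyloxy)propyl]-3-homofarnesyl-3,4-dimethylcyclohexylidene]propanal | CC(C)=CCC/C(C)=C/CC/C(C)=C/CC[C@]1(C)[C@H](C)CC/C(=C(\C)C=O)[C@H]1CCCO[Si](C)(C)C(C)(C)C | intermediate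
24 | (2Z)-2-[(2S,3R,4R)-3-homofarnesyl-2-(3-hydroxypropyl)-3,4-dimethylcyclohexylidene]propanal | CC(C)=CCC/C(C)=C/CC/C(C)=C/CC[C@]1(C)[C@H](C)CC/C(=C(\C)C=O)[C@H]1CCCO | target

Total step count: 9. Longest linear sequence: 7 steps (2, 3, 4, 5, 6, 7, 9; the branch through step 1 is equally long).

Steps most likely to fail

Step 4 (proposed new method). The ethylene insertion may show insufficient enantiofacial discrimination, the rhodacycle may lose CO, or the cyclobutenone may open thermally and oligomerise as the free vinylketene. The fallback uses known chemistry, sets out from 2 and returns at 12. Iodide 2 is converted by iodine–lithium exchange (t-BuLi, giving 7) and transmetalation with ZnCl2 into homofarnesylzinc chloride F1. Negishi coupling of F1 with commercial 3-bromo-4-methylanisole (Pd(PPh3)4) should give 2-homofarnesyl-4-methoxy-1-methylbenzene F2. Birch reduction (Li, NH3, t-BuOH, THF; isolated trisubstituted alkenes are not reduced) should give 5-homofarnesyl-1-methoxy-4-methylcyclohexa-1,4-diene F3. Mild hydrolysis of the enol ether (oxalic acid, aq. MeOH) should give the β,γ-unsaturated ketone 3-homofarnesyl-4-methylcyclohex-3-en-1-one F4. A cinchona-derived chiral primary amine with a carboxylic acid co-catalyst then isomerises the alkene into conjugation through a dienamine with face-selective γ-protonation, which is expected to give 12.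

Step 5. The enolate may equilibrate or be O-allylated, and facial selectivity in the allylation next to the quaternary carbon may be poor. The fallback sets out from 12 and returns at 14. After the same cuprate addition the enolate 13 is trapped on oxygen with allyl chloroformate to give allyl (3R,4R)-3-homofarnesyl-3,4-dimethylcyclohex-1-en-1-yl carbonate F5. Catalytic Pd(PPh3)4 (zerovalent palladium) should then trigger decarboxylative Tsuji–Trost allylation, in which the allyl group is delivered regiospecifically within the π-allyl palladium enolate ion pair to give 14.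

Step 9. The vinyllithium may enolise the hindered ketone instead of adding, and the acid step may scramble the E/Z geometry of the tetrasubstituted enal. The fallback sets out from 16 and returns at 24; it needs no protecting group and fixes the geometry with a temporary ring. The primary alcohol of 16 is acylated with 2-bromopropanoyl bromide and pyridine to give 3-[(1S,2R,3R)-2-homofarnesyl-2,3-dimethyl-6-oxocyclohexyl]propyl 2-bromopropanoate F6. An intramolecular Reformatsky reaction with SmI2 (divalent samarium, high dilution, THF) should close the eight-membered β-hydroxy lactone F7. Dehydration (SOCl2, pyridine) should give the α,β-unsaturated eight-membered lactone F8, whose ring can only hold the Z alkene. Half-reduction with i-Bu2AlH at −78 °C should give the eight-membered lactol F9, which is expected to open to the hydroxy enal 24.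

Further compounds
F1 | step 4 | homofarnesylzinc chloride | Cl[Zn]CC/C=C(\C)CC/C=C(\C)CCC=C(C)C
F2 | step 4 | 2-homofarnesyl-4-methoxy-1-methylbenzene | COc1ccc(C)c(CC/C=C(\C)CC/C=C(\C)CCC=C(C)C)c1
F3 | step 4 | 5-homofarnesyl-1-methoxy-4-methylcyclohexa-1,4-diene | COC1=CCC(C)=C(CC/C=C(\C)CC/C=C(\C)CCC=C(C)C)C1
F4 | step 4 | 3-homofarnesyl-4-methylcyclohex-3-en-1-one | O=C1CCC(C)=C(CC/C=C(\C)CC/C=C(\C)CCC=C(C)C)C1
F5 | step 5 | allyl (3R,4R)-3-homofarnesyl-3,4-dimethylcyclohex-1-en-1-yl carbonate | CC(C)=CCC/C(C)=C/CC/C(C)=C/CC[C@]1(C)[C@H](C)CCC(OC(=O)OCC=C)=C1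
F6 | step 9 | 3-[(1S,2R,3R)-2-homofarnesyl-2,3-dimethyl-6-oxocyclohexyl]propyl 2-bromopropanoate | CC(C)=CCC/C(C)=C/CC/C(C)=C/CC[C@]1(C)[C@H](C)CCC(=O)[C@H]1CCCOC(=O)C(C)Br
F7 | step 9 | eight-membered β-hydroxy lactone fused to the cyclohexane (hydroxyl on the former ketone carbon, methyl on the lactone α-carbon; these two centers not assigned) | CC(C)=CCC/C(C)=C/CC/C(C)=C/CC[C@]1(C)[C@H](C)CCC(O)(C(C)C2=O)[C@H]1CCCO2
F8 | step 9 | eight-membered α,β-unsaturated lactone with the Z tetrasubstituted alkene between the former ketone carbon and the methyl-bearing α-carbon | CC(C)=CCC/C(C)=C/CC/C(C)=C/CC[C@]1(C)[C@H](C)CC/C(=C(\C)C2=O)[C@H]1CCCO2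
F9 | step 9 | eight-membered lactol, ring-chain tautomer of 24 | CC(C)=CCC/C(C)=C/CC/C(C)=C/CC[C@]1(C)[C@H](C)CC/C(=C(\C)C2O)[C@H]1CCCO2
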